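**Retrosynthetic overview**

1. Target: (5′S,6E,6′E)-4,5′-retro-β,β-carotene (carotenoid numbering; ring A = cyclohexene C1–C6, ring B = cyclohexane C1′–C6′ carrying the only stereocentre, C5′). Enabling feature: the triene C8=C9(CH3)–C10H=C11H–C12H=C13(CH3) beside ring A, an unsubstituted E-vinylene between two methyl-branched E-alkenes, each the syn-adduct of H–Zr (to a C8≡C9–CH3 alkyne on the exocyclic C6=C7 of ring A) or of CH3–Al (to a terminal C12≡C13 alkyne).
2. Key disconnection, one pot, four components: C9–C10, C11–C12 and C13–CH3, giving the ring-A dienyne (C13), (E)-BrCH=CHI, AlMe3 and the ring-B hexaenyne (C24).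
3. C24 hexaenyne: from the ring-B enyne (C13) by two hydrozirconation/Negishi couplings (C9′–C10′, C13′–C14′) with two E-bromo-enyne blocks, both made from the same (E)-BrCH=CHI.
4. Ring-B enyne: enol triflate of (6S)-dihydrocyclocitral plus propyne (C7′–C8′). Ring-A dienyne: α-cyclocitral plus propynyl Grignard, then a stereospecific syn-dehydration that fixes 6E.
5. Ring order: ring B is the only ring built (cation–olefin cyclisation of (S)-citronellal enol acetate, step 2; C5′ from the chiral pool); ring A is bought as α-cyclocitral.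

Key step: step 14

Remark: rac-α-cyclocitral is taken as a purchasable aroma chemical and used as the racemate (ring A has no stereocentre in the target); every step from step 11 on is run at or below 45 °C under argon in the dark, because the ring-B terminus (C5′–H cis to C8′ across C6′=C7′) can undergo a thermal 1,5-hydrogen shift and the polyenes isomerise in light.

**Route**

Step 1
Reactants: 1 (S)-citronellal [(3S)-3,7-dimethyloct-6-enal]
Product: 2 (3S)-3,7-dimethylocta-1,6-dien-1-yl acetate (E/Z mixture at the enol double bond)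
Conditions: Ac2O, KOAc, Et3N, 120 °C
Reagents that add atoms: acetic anhydride CC(=O)OC(C)=O
Why: Base-mediated O-acetylation of the aldehyde enolate (enol ester formation) turns the carbonyl into the nucleophilic enol acetate needed in step 2 without touching the C3 stereocentre, which is not α to the carbonyl.

Step 2
Reactants: 2 (3S)-3,7-dimethylocta-1,6-dien-1-yl acetate
Product: 3 (1R,6S)-2,2,6-trimethylcyclohexane-1-carbaldehyde (trans; the cis C1 epimer may accompany it)
Conditions: 85% H3PO4, toluene, 100 °C; H2O work-up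
Reagents that add atoms: none
Why: Brønsted-acid cation–olefin cyclisation: protonation of the trisubstituted alkene gives a tertiary cation that is captured by the enol acetate carbon to close the six-membered ring B, hydrolysis of the acetoxycarbenium ion releases the aldehyde, the methyl-bearing centre (C5′ of the target) is inherited unchanged from 1, and the new formyl-bearing centre (trans preferred) is irrelevant because it becomes sp2 in step 3.

Step 3
Reactants: 3 (1R,6S)-2,2,6-trimethylcyclohexane-1-carbaldehyde
Product: 4 [(E)-((6S)-2,2,6-trimethylcyclohexylidene)methyl] trifluoromethanesulfonate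
Conditions: KN(SiMe3)2, THF, −78 °C; PhNTf2, −78 → 0 °C
Reagents that add atoms: N-phenylbis(trifluoromethanesulfonimide) O=S(=O)(N(c1ccccc1)S(=O)(=O)C(F)(F)F)C(F)(F)F
Why: O-Sulfonylation of the potassium enolate of an α,α-disubstituted aldehyde (enol triflate synthesis): both C1 epimers of 3 converge on one enolate, and the geometry with oxygen syn to the CH(CH3) carbon (C5′) should dominate because the alternative forces oxygen against the gem-dimethyl carbon (allylic 1,3-strain), any minor Z isomer being removed by chromatography.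

Step 4
Reactants: 4 [(E)-((6S)-2,2,6-trimethylcyclohexylidene)methyl] trifluoromethanesulfonate
Product: 5 (3S)-2-[(E)-but-2-yn-1-ylidene]-1,1,3-trimethylcyclohexane (ring-B enyne)
Conditions: propyne, PdCl2(PPh3)2 (3 mol%), CuI (6 mol%), i-Pr2NH, THF, 0 → 23 °C
Reagents that add atoms: propyne CC#C
Why: Sonogashira coupling of the enol triflate with propyne proceeds with retention at the sp2 carbon, so the C6′=C7′ geometry of 4 is carried into the enyne and C5′ is untouched.

Step 5
Reactants: 6 rac-α-cyclocitral (2,6,6-trimethylcyclohex-2-ene-1-carbaldehyde)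
Product: 7 rac-(1R)-1-[(1R)-2,6,6-trimethylcyclohex-2-en-1-yl]but-2-yn-1-ol (like diastereomer)
Conditions: 1-propynylmagnesium bromide, THF, −78 → 0 °C; H2O; chromatography
Reagents that add atoms: 1-propynylmagnesium bromide CC#C[Mg]Br
Why: 1,2-Addition of the alkynyl Grignard reagent to the aldehyde (little enolisation with an sp carbanion), for which a Felkin–Anh trajectory anti to the quaternary ring carbon should favour the like diastereomer, which is separated from its epimer and carries the relative configuration that step 6 translates into alkene geometry.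

Step 6
Reactants: 7 rac-(1R)-1-[(1R)-2,6,6-trimethylcyclohex-2-en-1-yl]but-2-yn-1-ol
Product: 8 (6E)-6-(but-2-yn-1-ylidene)-1,5,5-trimethylcyclohex-1-ene (ring-A dienyne)
Conditions: Burgess reagent (methyl N-(triethylammoniosulfonyl)carbamate), toluene, 50 °C
Reagents that add atoms: none
Why: Burgess dehydration is an intramolecular syn-elimination (Ei) of the sulfamate ester, and since the ring C–H next to the carbinol is the only β-hydrogen, the like configuration of 7 places the alkynyl group on the side of the gem-dimethyl carbon in the syn-periplanar transition state, which should give the 6E dienyne stereospecifically.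

Step 7
Reactants: 9 acetylene
Product: 10 (E)-1-bromo-2-iodoethene
Conditions: IBr, 48% aq. HBr, 0 °C
Reagents that add atoms: iodine monobromide IBr
Why: Electrophilic addition of I–Br to acetylene is anti (iodonium opening by bromide), which gives the E-dihaloethene.

Step 8
Reactants: 10 (E)-1-bromo-2-iodoethene
Product: 11 (E)-1-bromopent-1-en-3-yne
Conditions: 1-propynylmagnesium bromide, ZnBr2, THF, 0 °C; then 10, Pd(PPh3)4 (2 mol%), 0 → 23 °C
Reagents that add atoms: 1-propynylmagnesium bromide CC#C[Mg]Br
Why: Negishi alkynylation: zerovalent palladium inserts into the C–I bond far faster than into C–Br, so the alkynylzinc made in the flask replaces only iodine, with retention of the E geometry.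

Step 9
Reactants: 12 1,4-bis(trimethylsilyl)buta-1,3-diyne
Product: 13 buta-1,3-diyn-1-yl(trimethyl)silane
Conditions: MeLi·LiBr (1.0 equiv), Et2O, 23 °C; then H2O
Reagents that add atoms: none
Why: Nucleophilic cleavage of one C(sp)–Si bond by MeLi gives the lithium diynide, whose negative charge protects the second silyl group, so protonation delivers the mono-silyl diyne.

Step 10
Reactants: 13 buta-1,3-diyn-1-yl(trimethyl)silane; 10 (E)-1-bromo-2-iodoethene
Product: 15 [(3E,5E)-6-bromohexa-3,5-dien-1-yn-1-yl](trimethyl)silane, via alkenylzirconocene chloride 14 (not isolated)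
Conditions: Cp2Zr(H)Cl (1.0 equiv), THF, 23 °C; then 10, Pd(PPh3)4 (3 mol%), 23 °C
Reagents that add atoms: none
Why: syn-Hydrozirconation of the terminal alkyne (Zr on the terminal carbon, the silylated alkyne reacting much more slowly) followed by Pd-catalysed alkenyl–alkenyl coupling at the C–I bond of 10 with retention (Negishi coupling of an alkenylzirconocene) should give the E,E-bromodienyne.

Step 11
Reactants: 5 ring-B enyne; 11 (E)-1-bromopent-1-en-3-yne
Product: 18 (3S)-1,1,3-trimethyl-2-[(2E,4E)-3-methylocta-2,4-dien-6-yn-1-ylidene]cyclohexane (exocyclic C6′=C7′ E), via dienylzirconocene chloride 16 (not isolated), via dienylzinc chloride 17 (not isolated)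
Conditions: Cp2Zr(H)Cl (1.1 equiv), THF, 23 → 45 °C; ZnCl2 (1.1 equiv), 0 °C; 11, Pd(PPh3)4 (5 mol%), 23 °C
Reagents that add atoms: none
Why: Hydrozirconation–Negishi coupling: syn H–Zr addition to the methylalkyne places Zr on the less hindered methyl-bearing carbon (C9′), and Zr-to-Zn exchange and Pd-catalysed coupling with the alkenyl bromide then form C9′–C10′ with retention at both partners, which fixes the E C8′=C9′ alkene while C5′ and the C6′=C7′ geometry are not involved.

Step 12
Reactants: 18 ring-B trienyne; 15 [(3E,5E)-6-bromohexa-3,5-dien-1-yn-1-yl](trimethyl)silane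
Product: 21 trimethyl{(3E,5E,7E,9E,11E)-7,11-dimethyl-13-[(E,6S)-2,2,6-trimethylcyclohexylidene]trideca-3,5,7,9,11-pentaen-1-yn-1-yl}silane, via tetraenylzirconocene chloride 19 (not isolated), via tetraenylzinc chloride 20 (not isolated)
Conditions: Cp2Zr(H)Cl (1.1 equiv), THF, 23 → 40 °C; ZnCl2 (1.1 equiv), 0 °C; 15, Pd2(dba)3 (2.5 mol%), P(2-furyl)3 (10 mol%), 23 °C
Reagents that add atoms: none
Why: Second hydrozirconation–Negishi coupling of the same type: the alkyne is the site most reactive toward Cp2Zr(H)Cl, Zr again goes to the methyl-bearing carbon (C13′), and coupling with bromide 15 forms C13′–C14′ with retention, setting the E C12′=C13′ alkene.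

Step 13
Reactants: 21 silyl-capped C24 hexaenyne
Product: 22 (3S)-2-[(2E,4E,6E,8E,10E)-3,7-dimethyltrideca-2,4,6,8,10-pentaen-12-yn-1-ylidene]-1,1,3-trimethylcyclohexane (exocyclic C6′=C7′ E; ring-B C24 hexaenyne)
Conditions: K2CO3 (0.2 equiv), MeOH–THF, 23 °C
Reagents that add atoms: none
Why: Protodesilylation of the alkynylsilane by methoxide (catalytic K2CO3 in MeOH) frees the terminal alkyne under conditions far too weakly basic to deprotonate the allylic C5′–H.

Step 14
Reactants: 22 ring-B C24 hexaenyne; 10 (E)-1-bromo-2-iodoethene; 8 ring-A dienyne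
Product: 27 (5′S,6E,6′E)-4,5′-retro-β,β-carotene (all-E chain), via heptaenyl(dimethyl)alane 23 (not isolated), via octaenyl bromide 24 (not isolated), via trienylzirconocene chloride 25 (not isolated), via trienylzinc chloride 26 (not isolated)
Conditions: (a) 22, AlMe3 (2 equiv), Cp2ZrCl2 (20 mol%), CH2Cl2, 23 °C, then volatiles removed in vacuo; (b) THF, 10 (1.0 equiv), Pd2(dba)3 (2.5 mol%), P(2-furyl)3 (10 mol%), 0 → 23 °C; (c) separately 8, Cp2Zr(H)Cl (1.1 equiv), THF, 23 → 40 °C, then ZnCl2 (1.1 equiv), transferred into (b), 23 → 40 °C; argon, dark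
Reagents that add atoms: trimethylaluminium C[Al](C)C
Why: Zr-catalysed syn-methylalumination of the terminal alkyne of 22 puts CH3 on C13 and Al on C12, and alane 23 is coupled by zerovalent palladium at the C–I bond of 10 (oxidative addition, transmetalation, reductive elimination with retention) to give bromide 24, while syn-hydrozirconation of 8 puts H on C8 and Zr on the methyl-bearing C9 and, after Zr-to-Zn exchange, trienylzinc 26 couples at the C–Br bond of 24 to form the C9–C10 bond. The closest known reaction type is the one-pot sequential Negishi alkenyl–alkenyl coupling of two different alkenylmetals at (E)-1-bromo-2-iodoethene, fed by Zr-catalysed methylalumination and by hydrozirconation of 1-alkenylpropynes. No ring is closed and no stereocentre is formed; C5′ lies far from every reacting atom and meets only organometallics below 40 °C, so it should not be epimerised and the 1,5-hydrogen shift at the ring-B terminus is avoided. Three alkene geometries are fixed in this one operation: C12=C13 is E because CH3 and Al add syn, C10=C11 is E because both couplings retain the geometry of 10, and C8=C9 is E because H and Zr add syn and the coupling retains configuration. The selectivities needed are the regiochemistry of the two additions (Al on the terminal C12; Zr on C9, the less hindered alkyne carbon, reinforced by equilibration of regioisomeric alkenylzirconocenes with the slight excess of Cp2Zr(H)Cl) and iodide-before-bromide chemoselectivity, secured by the much faster oxidative addition into C–I and by adding 26 only after 23 is consumed. The substrates help in that 8 carries its only alkyne as a methylalkyne on the hindered exocyclic diene and 22 its only terminal alkyne, so each metal reagent has a single site.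

**Compound list**

1 | (S)-citronellal | O=CC[C@@H](C)CCC=C(C)C | starting material
2 | (3S)-3,7-dimethylocta-1,6-dien-1-yl acetate (E/Z mixture) | CC(=O)OC=C[C@@H](C)CCC=C(C)C | intermediate
3 | (1R,6S)-2,2,6-trimethylcyclohexane-1-carbaldehyde | O=C[C@@H]1[C@@H](C)CCCC1(C)C | intermediate
4 | [(E)-((6S)-2,2,6-trimethylcyclohexylidene)methyl] trifluoromethanesulfonate | O=S(=O)(O/C=C1\[C@@H](C)CCCC1(C)C)C(F)(F)F | intermediate
5 | (3S)-2-[(E)-but-2-yn-1-ylidene]-1,1,3-trimethylcyclohexane | CC#C/C=C1\[C@@H](C)CCCC1(C)C | intermediate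
6 | rac-α-cyclocitral | O=CC1C(C)=CCCC1(C)C | starting material
7 | rac-(1R)-1-[(1R)-2,6,6-trimethylcyclohex-2-en-1-yl]but-2-yn-1-ol (like; one enantiomer drawn) | CC#C[C@H](O)[C@H]1C(C)=CCCC1(C)C | intermediate
8 | (6E)-6-(but-2-yn-1-ylidene)-1,5,5-trimethylcyclohex-1-ene | CC1=CCCC(C)(C)\C1=C/C#CC | intermediate
9 | acetylene | C#C | starting material
10 | (E)-1-bromo-2-iodoethene | Br/C=C/I | intermediate
11 | (E)-1-bromopent-1-en-3-yne | CC#C/C=C/Br | intermediate
12 | 1,4-bis(trimethylsilyl)buta-1,3-diyne | C[Si](C)(C)C#CC#C[Si](C)(C)C | starting material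
13 | buta-1,3-diyn-1-yl(trimethyl)silane | C#CC#C[Si](C)(C)C | intermediate
14 | chlorobis(cyclopentadienyl)[(E)-4-(trimethylsilyl)but-1-en-3-yn-1-yl]zirconium (not isolated) | C[Si](C)(C)C#C/C=C/[Zr](Cl)(C1C=CC=C1)C1C=CC=C1 | intermediate
15 | [(3E,5E)-6-bromohexa-3,5-dien-1-yn-1-yl](trimethyl)silane | C[Si](C)(C)C#C/C=C/C=C/Br | intermediate
16 | chlorobis(cyclopentadienyl){(2E)-4-[(E,6S)-2,2,6-trimethylcyclohexylidene]but-2-en-2-yl}zirconium (not isolated) | Cl[Zr](C1C=CC=C1)(C1C=CC=C1)/C(C)=C/C=C2\[C@@H](C)CCCC2(C)C | intermediate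
17 | chloro{(2E)-4-[(E,6S)-2,2,6-trimethylcyclohexylidene]but-2-en-2-yl}zinc (not isolated) | Cl[Zn]/C(C)=C/C=C1\[C@@H](C)CCCC1(C)C | intermediate
18 | (3S)-1,1,3-trimethyl-2-[(2E,4E)-3-methylocta-2,4-dien-6-yn-1-ylidene]cyclohexane (exocyclic alkene E) | CC#C/C=C/C(C)=C/C=C1\[C@@H](C)CCCC1(C)C | intermediate
19 | chlorobis(cyclopentadienyl){(2E,4E,6E)-6-methyl-8-[(E,6S)-2,2,6-trimethylcyclohexylidene]octa-2,4,6-trien-2-yl}zirconium (not isolated) | Cl[Zr](C1C=CC=C1)(C1C=CC=C1)/C(C)=C/C=C/C(C)=C/C=C2\[C@@H](C)CCCC2(C)C | intermediate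
20 | chloro{(2E,4E,6E)-6-methyl-8-[(E,6S)-2,2,6-trimethylcyclohexylidene]octa-2,4,6-trien-2-yl}zinc (not isolated) | Cl[Zn]/C(C)=C/C=C/C(C)=C/C=C1\[C@@H](C)CCCC1(C)C | intermediate
21 | trimethyl{(3E,5E,7E,9E,11E)-7,11-dimethyl-13-[(E,6S)-2,2,6-trimethylcyclohexylidene]trideca-3,5,7,9,11-pentaen-1-yn-1-yl}silane | C[Si](C)(C)C#C/C=C/C=C/C(C)=C/C=C/C(C)=C/C=C1\[C@@H](C)CCCC1(C)C | intermediate
22 | (3S)-2-[(2E,4E,6E,8E,10E)-3,7-dimethyltrideca-2,4,6,8,10-pentaen-12-yn-1-ylidene]-1,1,3-trimethylcyclohexane (exocyclic alkene E) | C#C/C=C/C=C/C(C)=C/C=C/C(C)=C/C=C1\[C@@H](C)CCCC1(C)C | intermediate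
23 | dimethyl{(1E,3E,5E,7E,9E,11E)-2,7,11-trimethyl-13-[(E,6S)-2,2,6-trimethylcyclohexylidene]trideca-1,3,5,7,9,11-hexaen-1-yl}alumane (not isolated) | C[Al](C)/C=C(C)/C=C/C=C/C(C)=C/C=C/C(C)=C/C=C1\[C@@H](C)CCCC1(C)C | intermediate
24 | (3S)-2-[(2E,4E,6E,8E,10E,12E,14E)-15-bromo-3,7,12-trimethylpentadeca-2,4,6,8,10,12,14-heptaen-1-ylidene]-1,1,3-trimethylcyclohexane (exocyclic alkene E; not isolated) | Br/C=C/C=C(C)/C=C/C=C/C(C)=C/C=C/C(C)=C/C=C1\[C@@H](C)CCCC1(C)C | intermediate
25 | chlorobis(cyclopentadienyl){(2E)-4-[(E)-2,6,6-trimethylcyclohex-2-en-1-ylidene]but-2-en-2-yl}zirconium (not isolated) | CC1=CCCC(C)(C)\C1=C/C=C(C)/[Zr](Cl)(C2C=CC=C2)C2C=CC=C2 | intermediate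
26 | chloro{(2E)-4-[(E)-2,6,6-trimethylcyclohex-2-en-1-ylidene]but-2-en-2-yl}zinc (not isolated) | CC1=CCCC(C)(C)\C1=C/C=C(C)/[Zn]Cl | intermediate
27 | (5′S,6E,6′E)-4,5′-retro-β,β-carotene (all-E) | CC1=CCCC(C)(C)\C1=C/C=C(C)/C=C/C=C(C)/C=C/C=C/C(C)=C/C=C/C(C)=C/C=C1\[C@@H](C)CCCC1(C)C | target

**Step count and risks**

Total steps: 14. Longest linear sequence: 8 steps (steps 1, 2, 3, 4, 11, 12, 13, 14).

Three steps most likely to fail:

1. Step 14. What may go wrong: transfer of a methyl group from the spent alane to octaenyl bromide 24, coupling of 26 with unreacted 10 in the crowded one-pot sequence, and E/Z isomerisation of the long polyene during the prolonged operation. Fallback, setting out from 22 and 8 and returning at 27: 22 is methylaluminated as in step 14 and alane 23 is coupled (Pd2(dba)3, P(2-furyl)3, THF) with commercial (E)-2-bromovinylboronic acid MIDA ester to give the octaenyl MIDA boronate F1, a solid that can be purified. 8 is hydrozirconated as in step 14 and zirconocene 25 is cleaved with I2 to give the ring-A trienyl iodide F2. Suzuki–Miyaura coupling of F1 with F2 (Pd(OAc)2, SPhos, aq. K3PO4, THF, 23–40 °C, slow release of the boronic acid) should then give 27 from two isolated, purified partners.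

2. Step 6. What may go wrong: ionisation of the propargylic sulfamate before the syn-elimination, which would erase the stereospecificity and give 6E/6Z mixtures; or, one step earlier, poor facial selectivity in the alkynylation, so that too little like carbinol 7 is available. Fallback, setting out from 6 and returning at 8: 6 is deprotonated at its α-carbon (KN(SiMe3)2, THF, −78 °C) and the dienolate is O-sulfonylated with PhNTf2 to give the (E)-dienyl triflate F3 together with the (Z)-dienyl triflate F4. Sonogashira coupling of the mixture with propyne as in step 4 gives 8 and the (6Z)-dienyne F5, which are separated on AgNO3-impregnated silica; F5 can be re-equilibrated (I2, light) and recycled.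

3. Step 12. What may go wrong: hydrozirconation of the conjugated triene of 18 in competition with the alkyne, or placement of Zr on C12′ instead of C13′, giving regioisomeric coupling products. Fallback, setting out from 5 and 15 and returning at 21: 5 is hydrozirconated and transmetalated as in step 11, and dienylzinc chloride 17 is coupled at the C–I bond of 10 (Pd(PPh3)4, THF) to give the ring-B trienyl bromide F6. 15 is coupled with ethynylzinc bromide (from ethynylmagnesium bromide and ZnBr2, Pd(PPh3)4) to give the silyl dienediyne F7. Zr-catalysed methylalumination of the terminal alkyne of F7 (AlMe3, Cp2ZrCl2, CH2Cl2) gives the trienynyl(dimethyl)alane F8, which is coupled with F6 (Pd2(dba)3, P(2-furyl)3, THF) to give 21; the C12′=C13′ alkene then comes from syn CH3–Al addition instead of H–Zr addition.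

Further compounds
F1 | step 14 | 6-methyl-2-{(1E,3E,5E,7E,9E,11E,13E)-4,9,13-trimethyl-15-[(E,6S)-2,2,6-trimethylcyclohexylidene]pentadeca-1,3,5,7,9,11,13-heptaen-1-yl}-1,3,6,2-dioxazaborocane-4,8-dione | CN1CC(=O)OB(OC(=O)C1)/C=C/C=C(C)/C=C/C=C/C(C)=C/C=C/C(C)=C/C=C1\[C@@H](C)CCCC1(C)C
F2 | step 14 | (6E)-6-[(2E)-3-iodobut-2-en-1-ylidene]-1,5,5-trimethylcyclohex-1-ene | CC1=CCCC(C)(C)\C1=C/C=C(C)/I
F3 | step 6 | [(E)-(2,6,6-trimethylcyclohex-2-en-1-ylidene)methyl] trifluoromethanesulfonate | CC1=CCCC(C)(C)\C1=C/OS(=O)(=O)C(F)(F)F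
F4 | step 6 | [(Z)-(2,6,6-trimethylcyclohex-2-en-1-ylidene)methyl] trifluoromethanesulfonate | CC1=CCCC(C)(C)/C1=C/OS(=O)(=O)C(F)(F)F
F5 | step 6 | (6Z)-6-(but-2-yn-1-ylidene)-1,5,5-trimethylcyclohex-1-ene | CC1=CCCC(C)(C)/C1=C/C#CC
F6 | step 12 | (3S)-2-[(2E,4E)-5-bromo-3-methylpenta-2,4-dien-1-ylidene]-1,1,3-trimethylcyclohexane (exocyclic alkene E) | Br/C=C/C(C)=C/C=C1\[C@@H](C)CCCC1(C)C
F7 | step 12 | trimethyl[(3E,5E)-octa-3,5-diene-1,7-diyn-1-yl]silane | C#C/C=C/C=C/C#C[Si](C)(C)C
F8 | step 12 | dimethyl[(1E,3E,5E)-2-methyl-8-(trimethylsilyl)octa-1,3,5-trien-7-yn-1-yl]alumane | C[Al](C)/C=C(C)/C=C/C=C/C#C[Si](C)(C)C
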